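The benzo ring of the indoxyl carries N1 (at C7a) and the C3 carbonyl (at C3a) on adjacent carbons, the retron of benzyne, while N1–C2–C3 is an α-amino acid unit. The key step therefore joins three components in one pot. The anion of an N-tosyl (indol-3-yl)glycine ester adds to benzyne, and the aryl anion closes the five-membered ring on the ester. Toluenesulfinate then leaves N1 to unveil the C2=N1 ketimine, and a second indole adds at C2 to create the quaternary carbon. Tosyl thus serves as activator and as internal oxidant. The precursor is an acyclic amino ester made in one step from indole, ethyl glyoxylate and TsNH2.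

Key step: step 2

Remark: C2 of the target bears two identical indol-3-yl groups, so the target is achiral and the amino ester precursor is used as the racemate. Ethyl glyoxylate is taken as the commercial solution in toluene.

Step 1
Reactants: 1 indole; 2 ethyl glyoxylate; 3 p-toluenesulfonamide
Product: 5 ethyl 2-(1H-indol-3-yl)-2-(tosylamino)acetate (racemic), via ethyl 2-(tosylimino)acetate 4 (not isolated)
Conditions: 2 (1.2 equiv, 50% in toluene), 3 (1.2 equiv), Cu(OTf)2 (5 mol %), 4 Å MS, CH2Cl2, rt; then 1, 0 °C to rt
Reagents that add atoms: none
Why: Three-component aza-Friedel–Crafts reaction, in which the Lewis acid condenses 3 with the aldehyde of 2 to the strongly electrophilic N-sulfonyl imino ester 4, which is attacked by C3, the most nucleophilic position of indole; the new stereocentre forms as a racemate, which is harmless because step 2 erases it.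

Step 2
Reactants: 5 ethyl 2-(1H-indol-3-yl)-2-(tosylamino)acetate; 6 2-(trimethylsilyl)phenyl trifluoromethanesulfonate; 1 indole
Product: 10 2,2-bis(1H-indol-3-yl)indolin-3-one, via benzyne 7 (not isolated), via 2-(1H-indol-3-yl)-1-tosylindolin-3-one 8 (not isolated), via 2-(1H-indol-3-yl)-3H-indol-3-one 9 (not isolated)
Conditions: 6 (1.2 equiv), CsF (3 equiv), MeCN, rt, Ar; then DBU (2 equiv), 70 °C; then 1 (1.5 equiv), AcOH, 50 °C (one pot)
Reagents that add atoms: none
Why: Proposed new method: CsF frees benzyne 7 from 6 and deprotonates only the sulfonamide N–H of 5, the nitrogen anion adds to 7 (N1–C7a) and, as no N–H remains on that nitrogen, the ortho aryl anion attacks the ester carbonyl and expels ethoxide (C3–C3a), which closes the five-membered ring of 8 in a 5-exo-trig mode. Up to this point the step is the known formal [3+2] annulation of arynes with N-sulfonyl α-amino esters and with indole-2-carboxylates. New is the continuation in the same flask: DBU converts 8 fully into its C2 enolate, which on heating expels p-toluenesulfinate from N1 as soon as sulfur bends out of the ring plane and the N–S σ* orbital overlaps with the enolate π system, the closest known reaction type being the base-induced 1,2-elimination of sulfinate from N-sulfonyl α-amino esters and ketones that delivers imines, pyrroles and isoquinolines, and the push-pull conjugation of the new C2=N1 bond with the indol-3-yl group in 9 compensates for the lost enolate stabilisation. In AcOH the protonated ketimine 9 is attacked at C2 by C3 of indole 1, a known aza-Friedel–Crafts addition to 3H-indol-3-ones, and reversible C2 adducts of sulfinate or ethanol re-ionise and drain into the same product. No stereocentre is created, because C2 ends with two identical indol-3-yl groups and the racemic centre of 5 is erased in 9. The step needs attack of the sulfonamide nitrogen in preference to the indole nitrogen and acylation in preference to protonation or Truce–Smiles aryl transfer, which the large acidity gap between the two N–H types, the five-membered transition state next to the ester, the electron-rich tolyl ring and the late addition of 1 (only after 6 is used up) should secure.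

Compound list
1 | indole | c1ccc2[nH]ccc2c1 | starting material
2 | ethyl glyoxylate | CCOC(=O)C=O | starting material
3 | p-toluenesulfonamide | Cc1ccc(cc1)S(N)(=O)=O | starting material
4 | ethyl (E)-2-(tosylimino)acetate | CCOC(=O)/C=N/S(=O)(=O)c1ccc(C)cc1 | intermediate
5 | ethyl 2-(1H-indol-3-yl)-2-(tosylamino)acetate (racemic) | CCOC(=O)C(NS(=O)(=O)c1ccc(C)cc1)c1c[nH]c2ccccc12 | intermediate
6 | 2-(trimethylsilyl)phenyl trifluoromethanesulfonate | C[Si](C)(C)c1ccccc1OS(=O)(=O)C(F)(F)F | starting material
7 | benzyne | C1#CC=CC=C1 | intermediate
8 | 2-(1H-indol-3-yl)-1-tosylindolin-3-one (racemic) | Cc1ccc(cc1)S(=O)(=O)N1c2ccccc2C(=O)C1c1c[nH]c2ccccc12 | intermediate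
9 | 2-(1H-indol-3-yl)-3H-indol-3-one | O=C1C(=Nc2ccccc12)c1c[nH]c2ccccc12 | intermediate
10 | 2,2-bis(1H-indol-3-yl)indolin-3-one (2,2-bis(3'-indolyl)indoxyl) | O=C1c2ccccc2NC1(c1c[nH]c2ccccc12)c1c[nH]c2ccccc12 | target

Total step count: 2
Longest linear sequence: 2 (1 to 5 to 10)

Steps most likely to fail. The route has only two steps, so step 2 is entered twice, once for each of its two independent failure processes.

1) Step 2 (labelled), loss of sulfinate.
- **Risk:** The elimination may stall at the aromatic enolate of 8, because the N–S bond lies close to the nodal plane of the enolate π system.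
- **Fallback:** It uses known chemistry only, keeps the benzyne annulation and replaces the internal oxidant by air. It sets out from 1 and 2.
- 2-(Trimethylsilyl)ethanesulfonamide takes the place of 3 in the aza-Friedel–Crafts reaction. This should pass through ethyl (E)-2-{[2-(trimethylsilyl)ethyl]sulfonylimino}acetate F1 and give ethyl 2-(1H-indol-3-yl)-2-{[2-(trimethylsilyl)ethyl]sulfonylamino}acetate F2.
- Annulation with 6 and CsF in MeCN should give 2-(1H-indol-3-yl)-1-{[2-(trimethylsilyl)ethyl]sulfonyl}indolin-3-one F3.
- Bu4NF in THF should remove the sulfonyl group by the usual fluoride-induced fragmentation to give 2-(1H-indol-3-yl)indolin-3-one F4.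
- The familiar autoxidation of N–H indoxyls in air brings the sequence back to the route at 9, which is treated with 1 in AcOH as in the last stage of step 2.

2) Step 2 (labelled), capture of benzyne.
- **Risk:** Arylation of the indole nitrogen, or protonation of the aryl anion by the indole N–H before ring closure, may compete with the annulation.
- **Fallback:** It uses known chemistry only and removes the competing N–H. It sets out from 1 and 2 and runs through the amino ester F2.
- NaH (2 equiv) turns F2 into its dianion. The more basic indolide nitrogen takes up Boc2O (1 equiv) to give ethyl 2-[1-(tert-butoxycarbonyl)indol-3-yl]-2-{[2-(trimethylsilyl)ethyl]sulfonylamino}acetate F5.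
- Annulation with 6 and CsF, now with a single N–H in the substrate, should give tert-butyl 3-(3-oxo-1-{[2-(trimethylsilyl)ethyl]sulfonyl}indolin-2-yl)indole-1-carboxylate F6.
- TFA in CH2Cl2 cleaves the carbamate to the N-sulfonyl indoxyl F3. Bu4NF and then air lead through the N–H indoxyl F4 back to the route at 9.

3) Step 1, double alkylation and incomplete condensation.
- **Risk:** Acid-promoted exchange of the sulfonamide for a second indole, and sluggish dehydrative imine formation, may erode the mono-adduct.
- **Fallback:** It sets out from 2, which is heated with p-toluenesulfonyl isocyanate in toluene. A [2+2] cycloaddition followed by loss of carbon dioxide forms the imine irreversibly and without water, so the sequence comes back to the route at 4.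
- After removal of the solvent, 4 takes up 1 at low temperature in the absence of any Brønsted acid. No compound outside the list is made (F0).

Further compounds
F1 | step 2 | ethyl (E)-2-{[2-(trimethylsilyl)ethyl]sulfonylimino}acetate | CCOC(=O)/C=N/S(=O)(=O)CC[Si](C)(C)C
F2 | step 2 | ethyl 2-(1H-indol-3-yl)-2-{[2-(trimethylsilyl)ethyl]sulfonylamino}acetate (racemic) | CCOC(=O)C(NS(=O)(=O)CC[Si](C)(C)C)c1c[nH]c2ccccc12
F3 | step 2 | 2-(1H-indol-3-yl)-1-{[2-(trimethylsilyl)ethyl]sulfonyl}indolin-3-one (racemic) | O=C1c2ccccc2N(S(=O)(=O)CC[Si](C)(C)C)C1c1c[nH]c2ccccc12
F4 | step 2 | 2-(1H-indol-3-yl)indolin-3-one (racemic) | O=C1c2ccccc2NC1c1c[nH]c2ccccc12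
F5 | step 2 | ethyl 2-[1-(tert-butoxycarbonyl)indol-3-yl]-2-{[2-(trimethylsilyl)ethyl]sulfonylamino}acetate (racemic) | CCOC(=O)C(NS(=O)(=O)CC[Si](C)(C)C)c1cn(C(=O)OC(C)(C)C)c2ccccc12
F6 | step 2 | tert-butyl 3-(3-oxo-1-{[2-(trimethylsilyl)ethyl]sulfonyl}indolin-2-yl)indole-1-carboxylate (racemic) | O=C1c2ccccc2N(S(=O)(=O)CC[Si](C)(C)C)C1c1cn(C(=O)OC(C)(C)C)c2ccccc12
F0 | step 1 | none | none
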